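**Plan**

- Benzofuran numbering is used: ring A is the fused benzene, ring B the dihydrofuran, ring C the pendant 3,4-dihydroxy-5-methoxyphenyl group.
- Retrosynthetic cuts, in order: the enal C=C at C5 (Wittig, back through aldehyde and alcohol to a C5 ester); the C3 hydroxymethyl back to a C3 ester; the ring B bond C2–C3 (carbene C–H insertion); C3a–C3 (aryl iodide plus ethyl diazoacetate); O1–C2 (phenol plus benzyl alcohol).
- Enabling feature: C2 carries O1 and the electron-rich ring C, so in the ring-opened aryl benzyl ether its C–H bonds are the most hydridic ones and sit 1,5 to a carbene centred on C3.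
- Forward order: the ring C alcohol (from 5-hydroxyvanillin) and the ring A iodophenol (from ethyl vanillate) are joined at O1–C2, C3 is attached as a diazoacetate, ring B is closed by the insertion, and the C5 ester is then extended to the E-enal.
- Stereochemistry: C2 (R) comes from the chiral dirhodium carboxylate in the insertion; C3 is set by ethoxide equilibration of the ester to trans (3S after reduction); the E-alkene comes from a stabilised ylide.

Key step: step 6

Assumption: by analogy with insertions into simpler aryl benzyl ethers, the S-configured catalyst is taken to deliver 2R; were the sense reversed for this substrate, Rh2(R-PTTL)4 would be used with nothing else changed.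

**Route**

Step 1
Reactants: 1 5-hydroxyvanillin (3,4-dihydroxy-5-methoxybenzaldehyde)
Product: 2 3-methoxy-4,5-bis(methoxymethoxy)benzaldehyde
Conditions: MOMCl (2.6 equiv), iPr2NEt (3 equiv), CH2Cl2, 0 °C to rt
Reagents that add atoms: chloromethyl methyl ether (MOMCl), COCCl
Why: Williamson-type O-alkylation of both phenols by the reactive α-chloro ether under amine base should give the bis-MOM ether, the aldehyde being inert.

Step 2
Reactants: 2 3-methoxy-4,5-bis(methoxymethoxy)benzaldehyde
Product: 3 [3-methoxy-4,5-bis(methoxymethoxy)phenyl]methanol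
Conditions: NaBH4, MeOH, 0 °C; aq. NH4Cl
Reagents that add atoms: none
Why: Borohydride reduction of an aromatic aldehyde gives the benzyl alcohol, and the MOM acetals are stable to hydride.

Step 3
Reactants: 4 ethyl vanillate (ethyl 4-hydroxy-3-methoxybenzoate)
Product: 5 ethyl 4-hydroxy-3-iodo-5-methoxybenzoate
Conditions: NIS (1.05 equiv), TsOH·H2O (10 mol%), MeCN, rt, dark
Reagents that add atoms: N-iodosuccinimide (NIS), O=C1CCC(=O)N1I
Why: Electrophilic aromatic iodination is directed ortho by the phenol, whose para position is blocked by the ester, so only the free ortho carbon should be attacked.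

Step 4
Reactants: 5 ethyl 4-hydroxy-3-iodo-5-methoxybenzoate; 3 [3-methoxy-4,5-bis(methoxymethoxy)phenyl]methanol
Product: 6 ethyl 3-iodo-5-methoxy-4-{[3-methoxy-4,5-bis(methoxymethoxy)phenyl]methoxy}benzoate
Conditions: PPh3, DIAD, THF, 0 °C to rt
Reagents that add atoms: none
Why: Mitsunobu etherification should work because the acidic iodophenol (ortho iodine, para ester) displaces the primary benzylic oxyphosphonium, which also avoids an acid-labile electron-rich benzyl halide.

Step 5
Reactants: 6 ethyl 3-iodo-5-methoxy-4-{[3-methoxy-4,5-bis(methoxymethoxy)phenyl]methoxy}benzoate; 7 ethyl diazoacetate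
Product: 8 ethyl 3-(1-diazo-2-ethoxy-2-oxoethyl)-5-methoxy-4-{[3-methoxy-4,5-bis(methoxymethoxy)phenyl]methoxy}benzoate
Conditions: Pd(PPh3)4 (5 mol%), Ag2CO3 (0.5 equiv), Et3N (1.3 equiv), toluene, rt
Reagents that add atoms: none
Why: Palladium-catalysed cross-coupling of an aryl iodide with an acceptor diazo compound proceeds by oxidative addition to zerovalent palladium, base-assisted palladation of the diazoacetate C–H and reductive elimination at room temperature, so the diazo group should survive.

Step 6
Reactants: 8 ethyl 3-(1-diazo-2-ethoxy-2-oxoethyl)-5-methoxy-4-{[3-methoxy-4,5-bis(methoxymethoxy)phenyl]methoxy}benzoate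
Product: 10 diethyl (2R,3R)-7-methoxy-2-[3-methoxy-4,5-bis(methoxymethoxy)phenyl]-2,3-dihydro-1-benzofuran-3,5-dicarboxylate, via cis-diester 9 (not isolated)
Conditions: Rh2(S-PTTL)4 [dirhodium tetrakis(N-phthaloyl-(S)-tert-leucinate)] (1 mol%), toluene, −60 °C; then NaOEt (0.3 equiv), EtOH, 0 °C; AcOH quench
Reagents that add atoms: none
Why: The catalyst expels N2 from 8 to give a donor/acceptor carbene on divalent rhodium, whose electrophilic carbon C3 takes the hydridic benzylic C–H bond next to O1 in a concerted, asynchronous three-centre insertion that forms C2–C3; the closest known reaction type is the enantioselective intramolecular C–H insertion of 2-(benzyloxy)aryl diazoacetates to cis-2-aryl-2,3-dihydrobenzofuran-3-carboxylates with chiral dirhodium carboxylates. Ring B closes by 1,5-insertion through a five-membered transition state, the kinetically preferred mode for such carbenes. C2 is set by the catalyst, whose phthalimide-walled pocket distinguishes the two enantiotopic hydrogens of the O–CH2 group (2R assumed for the S catalyst), and the insertion is expected to place the C3 ester cis to ring C as in 9. C3 is then set under thermodynamic control, since substoichiometric ethoxide reversibly forms the benzylic ester enolate and reprotonation gives the trans (2R,3R) diester 10, while C2 has no acidic hydrogen. The step needs site selectivity over the methoxy and MOM C–H bonds, which is secured because none of them can reach C3 through a five-membered transition state and because the positive charge building at C2 is stabilised by O1 and the para-oxygenated ring C. Ethyl esters matched with ethoxide keep transesterification degenerate, and low temperature with little base should limit β-elimination of the ring A phenoxide from the enolate.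

Step 7
Reactants: 10 diethyl (2R,3R)-7-methoxy-2-[3-methoxy-4,5-bis(methoxymethoxy)phenyl]-2,3-dihydro-1-benzofuran-3,5-dicarboxylate
Product: 11 [(2R,3S)-3-(hydroxymethyl)-7-methoxy-2-[3-methoxy-4,5-bis(methoxymethoxy)phenyl]-2,3-dihydro-1-benzofuran-5-yl]methanol
Conditions: LiAlH4 (2.5 equiv), THF, 0 °C; aq. potassium sodium tartrate work-up
Reagents that add atoms: none
Why: Hydride reduction of both esters to primary alcohols is fast at 0 °C, the acetals and aryl ethers are inert, and the C3 descriptor changes to S only because the substituent priorities change.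

Step 8
Reactants: 11 [(2R,3S)-3-(hydroxymethyl)-7-methoxy-2-[3-methoxy-4,5-bis(methoxymethoxy)phenyl]-2,3-dihydro-1-benzofuran-5-yl]methanol
Product: 12 (2R,3S)-3-(hydroxymethyl)-7-methoxy-2-[3-methoxy-4,5-bis(methoxymethoxy)phenyl]-2,3-dihydro-1-benzofuran-5-carbaldehyde
Conditions: activated MnO2 (15 equiv), CH2Cl2, rt
Reagents that add atoms: none
Why: Chemoselective MnO2 oxidation should take only the benzylic alcohol at C5 and leave the non-activated primary alcohol on C3 untouched.

Step 9
Reactants: 12 (2R,3S)-3-(hydroxymethyl)-7-methoxy-2-[3-methoxy-4,5-bis(methoxymethoxy)phenyl]-2,3-dihydro-1-benzofuran-5-carbaldehyde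
Product: 13 (E)-3-[(2R,3S)-3-(hydroxymethyl)-7-methoxy-2-[3-methoxy-4,5-bis(methoxymethoxy)phenyl]-2,3-dihydro-1-benzofuran-5-yl]prop-2-enal
Conditions: Ph3P=CHCHO (1.3 equiv), toluene, 90 °C
Reagents that add atoms: (triphenylphosphoranylidene)acetaldehyde, O=CC=P(c1ccccc1)(c1ccccc1)c1ccccc1
Why: Wittig olefination with a stabilised formylmethylene ylide should give the E-enal, and the free primary alcohol does not interfere.

Step 10
Reactants: 13 (E)-3-[(2R,3S)-3-(hydroxymethyl)-7-methoxy-2-[3-methoxy-4,5-bis(methoxymethoxy)phenyl]-2,3-dihydro-1-benzofuran-5-yl]prop-2-enal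
Product: 14 cassyformin, (E)-3-[(2R,3S)-2-(3,4-dihydroxy-5-methoxyphenyl)-3-(hydroxymethyl)-7-methoxy-2,3-dihydro-1-benzofuran-5-yl]prop-2-enal
Conditions: 2 M aq. HCl, THF, 40 °C, degassed
Reagents that add atoms: none
Why: Acid-catalysed hydrolysis of the two aryl MOM acetals in alcohol-free aqueous medium should free the catechol without acetalising the enal or opening ring B, so C2 and C3 stay as set.

**Compound list**

1 | 5-hydroxyvanillin (3,4-dihydroxy-5-methoxybenzaldehyde) | COc1cc(C=O)cc(O)c1O | starting material
2 | 3-methoxy-4,5-bis(methoxymethoxy)benzaldehyde | COCOc1cc(C=O)cc(OC)c1OCOC | intermediate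
3 | [3-methoxy-4,5-bis(methoxymethoxy)phenyl]methanol | COCOc1cc(CO)cc(OC)c1OCOC | intermediate
4 | ethyl vanillate (ethyl 4-hydroxy-3-methoxybenzoate) | CCOC(=O)c1ccc(O)c(OC)c1 | starting material
5 | ethyl 4-hydroxy-3-iodo-5-methoxybenzoate | CCOC(=O)c1cc(I)c(O)c(OC)c1 | intermediate
6 | ethyl 3-iodo-5-methoxy-4-{[3-methoxy-4,5-bis(methoxymethoxy)phenyl]methoxy}benzoate | CCOC(=O)c1cc(I)c(OCc2cc(OC)c(OCOC)c(OCOC)c2)c(OC)c1 | intermediate
7 | ethyl diazoacetate | CCOC(=O)C=[N+]=[N-] | starting material
8 | ethyl 3-(1-diazo-2-ethoxy-2-oxoethyl)-5-methoxy-4-{[3-methoxy-4,5-bis(methoxymethoxy)phenyl]methoxy}benzoate | CCOC(=O)C(=[N+]=[N-])c1cc(C(=O)OCC)cc(OC)c1OCc1cc(OC)c(OCOC)c(OCOC)c1 | intermediate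
9 | diethyl (2R,3S)-7-methoxy-2-[3-methoxy-4,5-bis(methoxymethoxy)phenyl]-2,3-dihydro-1-benzofuran-3,5-dicarboxylate (cis) | COc1cc([C@@H]2Oc3c(OC)cc(C(=O)OCC)cc3[C@@H]2C(=O)OCC)cc(OCOC)c1OCOC | intermediate (not isolated)
10 | diethyl (2R,3R)-7-methoxy-2-[3-methoxy-4,5-bis(methoxymethoxy)phenyl]-2,3-dihydro-1-benzofuran-3,5-dicarboxylate (trans) | COc1cc([C@@H]2Oc3c(OC)cc(C(=O)OCC)cc3[C@H]2C(=O)OCC)cc(OCOC)c1OCOC | intermediate
11 | [(2R,3S)-3-(hydroxymethyl)-7-methoxy-2-[3-methoxy-4,5-bis(methoxymethoxy)phenyl]-2,3-dihydro-1-benzofuran-5-yl]methanol | COc1cc([C@@H]2Oc3c(OC)cc(CO)cc3[C@H]2CO)cc(OCOC)c1OCOC | intermediate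
12 | (2R,3S)-3-(hydroxymethyl)-7-methoxy-2-[3-methoxy-4,5-bis(methoxymethoxy)phenyl]-2,3-dihydro-1-benzofuran-5-carbaldehyde | COc1cc([C@@H]2Oc3c(OC)cc(C=O)cc3[C@H]2CO)cc(OCOC)c1OCOC | intermediate
13 | (E)-3-[(2R,3S)-3-(hydroxymethyl)-7-methoxy-2-[3-methoxy-4,5-bis(methoxymethoxy)phenyl]-2,3-dihydro-1-benzofuran-5-yl]prop-2-enal | COc1cc([C@@H]2Oc3c(OC)cc(/C=C/C=O)cc3[C@H]2CO)cc(OCOC)c1OCOC | intermediate
14 | cassyformin, (E)-3-[(2R,3S)-2-(3,4-dihydroxy-5-methoxyphenyl)-3-(hydroxymethyl)-7-methoxy-2,3-dihydro-1-benzofuran-5-yl]prop-2-enal | COc1cc([C@@H]2Oc3c(OC)cc(/C=C/C=O)cc3[C@H]2CO)cc(O)c1O | target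

**Step count**

Total steps: 10. Longest linear sequence: 9 steps (1 to 14 through steps 1, 2 and 4 to 10); the ring A branch from 4 contributes 8.

**Steps most likely to fail**

1. Step 6. The heavily oxygenated benzyl group may be discriminated less cleanly by the catalyst pocket than simpler benzyl ethers. In addition, the C3 enolate formed during equilibration can expel the ring A phenoxide (made a better leaving group by the para ester) and re-close, which would erode the configuration at C2. Either process lowers enantiomeric purity. The fallback replaces catalyst control by separation of diastereomers. It sets out from aldehyde 12 of insufficient enantiomeric purity. The single free hydroxyl is acylated with (1S)-camphanic chloride (Et3N, DMAP, CH2Cl2) to give [(2R,3S)-5-formyl-7-methoxy-2-[3-methoxy-4,5-bis(methoxymethoxy)phenyl]-2,3-dihydro-1-benzofuran-3-yl]methyl (1S,4R)-4,7,7-trimethyl-3-oxo-2-oxabicyclo[2.2.1]heptane-1-carboxylate F1. This would be freed from its minor diastereomer by crystallisation or chromatography. Methanolysis (K2CO3, MeOH, rt) then comes back to the route at 12, now as a single enantiomer.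

2. Step 5. Palladation of the diazoacetate at the aryl–palladium centre next to the bulky ortho benzyloxy group may be slow, leaving time for loss of nitrogen from the diazo ester and for protodeiodination. The fallback builds the C3a–C3 bond without a diazo partner and adds the diazo group afterwards. It sets out from iodide 6. Coupling with the Reformatsky reagent BrZnCH2CO2Et (from ethyl bromoacetate and zinc) under Pd(dba)2/P(t-Bu)3 in THF should give the arylacetate ethyl 3-(2-ethoxy-2-oxoethyl)-5-methoxy-4-{[3-methoxy-4,5-bis(methoxymethoxy)phenyl]methoxy}benzoate F2. Regitz diazo transfer with 4-acetamidobenzenesulfonyl azide and DBU in MeCN at 0 °C then comes back to the route at 8.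

3. Step 9. The para-alkoxy benzaldehyde is a sluggish electrophile, and the enal formed can be homologated a second time by the same ylide, so conversion and over-reaction are hard to balance. The fallback uses a masked two-carbon ylide whose product cannot react further. It sets out from aldehyde 12. Wittig reaction with (1,3-dioxolan-2-ylmethyl)triphenylphosphonium bromide and t-BuOK (2.2 equiv, THF, 0 °C to rt) should give [(2R,3S)-5-[2-(1,3-dioxolan-2-yl)ethenyl]-7-methoxy-2-[3-methoxy-4,5-bis(methoxymethoxy)phenyl]-2,3-dihydro-1-benzofuran-3-yl]methanol F3 as an E/Z mixture. Treatment with 2 M aq. HCl in THF at 40 °C should unmask the aldehyde, equilibrate the alkene to E and cleave both MOM ethers in one operation. The fallback thus comes back to the route at the target 14.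

**Further compounds**

F1 | step 6 | [(2R,3S)-5-formyl-7-methoxy-2-[3-methoxy-4,5-bis(methoxymethoxy)phenyl]-2,3-dihydro-1-benzofuran-3-yl]methyl (1S,4R)-4,7,7-trimethyl-3-oxo-2-oxabicyclo[2.2.1]heptane-1-carboxylate | COc1cc([C@@H]2Oc3c(OC)cc(C=O)cc3[C@H]2COC(=O)[C@@]23CC[C@@](C)(C(=O)O2)C3(C)C)cc(OCOC)c1OCOC
F2 | step 5 | ethyl 3-(2-ethoxy-2-oxoethyl)-5-methoxy-4-{[3-methoxy-4,5-bis(methoxymethoxy)phenyl]methoxy}benzoate | CCOC(=O)Cc1cc(C(=O)OCC)cc(OC)c1OCc1cc(OC)c(OCOC)c(OCOC)c1
F3 | step 9 | [(2R,3S)-5-[2-(1,3-dioxolan-2-yl)ethenyl]-7-methoxy-2-[3-methoxy-4,5-bis(methoxymethoxy)phenyl]-2,3-dihydro-1-benzofuran-3-yl]methanol, E/Z mixture | COc1cc([C@@H]2Oc3c(OC)cc(C=CC4OCCO4)cc3[C@H]2CO)cc(OCOC)c1OCOC
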